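Everything rests on cutting the seven-membered ring between C6 and C7. With C6 as a ketone, the C7 methylene and the C8=C9 alkene make up a β,γ-unsaturated ketone, which is what a photochemical 1,3-acyl shift leaves behind. One irradiation breaks the C6–C9 bond of a cyclopentanone and joins C6 to the terminal carbon of a C9 isopropenyl group, so ring B of a cis-diquinane gains two carbons and becomes the hydroazulene ring of the daucane. The precursor is a cis-fused diquinane C6 ketone carrying the angular C1 methyl, the C9 isopropenyl group, a 2α silyl ether and a 4α methoxymethyl ether; C5, C6 and C4 are set right after the ring expansion.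

Key step: step 8

Remark: daucane numbering is used for all bicyclic compounds and β means the face of the C1 methyl group; the side-chain centre that becomes C9 is racemic from step 1 and is carried as an epimer mixture (left undefined in the SMILES) because step 8 makes it trigonal.

Step 1
Reactants: 1 methyl 3-methylbut-2-enoate
Product: 3 methyl 2-(hydroxymethyl)-3-methylbut-3-enoate (racemic), via lithium dienolate 2 (not isolated)
Conditions: LiN(iPr)2, THF/DMPU, −78 °C; HCHO (gas, from paraformaldehyde), −78 °C; aq NH4Cl
Reagents that add atoms: formaldehyde, C=O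
Why: γ-Deprotonation of the senecioate gives the lithium dienolate, which adds to formaldehyde at its α-carbon (deconjugative aldol addition) and so places the isopropenyl group and a hydroxymethyl arm on the future C9; the new centre is racemic and is erased in step 8.

Step 2
Reactants: 3 methyl 2-(hydroxymethyl)-3-methylbut-3-enoate
Product: 4 methyl 2-(iodomethyl)-3-methylbut-3-enoate (racemic)
Conditions: I2, PPh3, imidazole, CH2Cl2, 0 °C
Reagents that add atoms: iodine, II
Why: Appel-type iodination replaces the primary hydroxyl through its oxyphosphonium salt under near-neutral conditions that should spare the β,γ-unsaturated ester.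

Step 3
Reactants: 4 methyl 2-(iodomethyl)-3-methylbut-3-enoate; 5 (S)-4-(tert-butyldimethylsilyloxy)cyclopent-2-enone
Product: 7 trimethylsilyl enol ether of the conjugate adduct (chain trans to the silyloxy group), via alkylzinc iodide 6 (not isolated)
Conditions: Zn dust (activated), THF, 35 °C; then 5, Me3SiCl, CuBr·SMe2 (10 mol %), DMPU, −40 → 0 °C
Reagents that add atoms: chlorotrimethylsilane, C[Si](C)(C)Cl
Why: Zinc insertion gives an ester-tolerant β-zincio ester (zinc homoenolate) whose copper-catalysed, silyl-chloride-accelerated conjugate addition delivers the chain to the β-carbon of the enone (future C1) anti to the silyloxy group and traps the enolate regiospecifically on the side away from that group, so β-elimination cannot occur; the new ring stereocentre is removed in step 4.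

Step 4
Reactants: 7 trimethylsilyl enol ether of the conjugate adduct
Product: 8 methyl 2-{[(5S)-5-(tert-butyldimethylsilyloxy)-3-oxocyclopent-1-en-1-yl]methyl}-3-methylbut-3-enoate (side-chain epimers)
Conditions: Pd(OAc)2 (1.1 equiv), MeCN, 25 °C
Reagents that add atoms: none
Why: Saegusa–Ito oxidation, in which the palladium enolate can only undergo β-hydride elimination toward the chain-bearing carbon, regenerates the enone with the side chain on its β-carbon and leaves the silyloxy stereocentre untouched.

Step 5
Reactants: 8 methyl 2-{[(5S)-5-(tert-butyldimethylsilyloxy)-3-oxocyclopent-1-en-1-yl]methyl}-3-methylbut-3-enoate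
Product: 10 cis-diquinane-4,6-dione (1β-methyl; 2α-OTBS; C9 isopropenyl), via lithium enolate 9 (not isolated)
Conditions: Me2CuLi (from MeLi and CuI), Et2O, −78 → −20 °C; then THF, 0 → 25 °C; aq NH4Cl
Reagents that add atoms: lithium dimethylcuprate, [Li+].C[Cu-]C
Why: Gilman cuprate 1,4-addition anti to the adjacent silyl ether sets the quaternary C1 (methyl trans to the C2 oxygen), and the regiodefined enolate then closes ring B by 5-exo-trig Dieckmann acylation on the side-chain ester, driven by β-diketonate formation; a bicyclo[3.3.0]octane can only be cis-fused, so C5 follows from C1.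

Step 6
Reactants: 10 cis-diquinane-4,6-dione
Product: 11 4α-hydroxy-cis-diquinan-6-one (2α-OTBS; C9 isopropenyl)
Conditions: NaBH4, MeOH/CH2Cl2, −78 °C
Reagents that add atoms: none
Why: Chemoselective borohydride mono-reduction of a 1,3-dione: the ring A carbonyl (C4) is flanked by a methylene and activated by the β-silyloxy group whereas C6 is shielded by the isopropenyl-bearing C9, and hydride enters from the convex face to give the 4α (endo) alcohol, a centre that is oxidised again in step 14.

Step 7
Reactants: 11 4α-hydroxy-cis-diquinan-6-one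
Product: 12 4α-(methoxymethoxy)-cis-diquinan-6-one (2α-OTBS; C9 isopropenyl)
Conditions: MOMCl, iPr2NEt, CH2Cl2, 0 → 25 °C
Reagents that add atoms: chloromethyl methyl ether, COCCl
Why: Standard acetal protection under mild amine base; an acetal is preferred to a silyl ether because it survives KOt-Bu in step 9, is a poorer leaving group β to the C6 ketone and can later be removed beside the silyl ethers.

Step 8
Reactants: 12 4α-(methoxymethoxy)-cis-diquinan-6-one
Product: 13 cis-fused hydroazulen-6-one (5β-H; 4α-OMOM; 2α-OTBS; C8=C9)
Conditions: hν (300 nm, Pyrex filter), degassed cyclohexane (0.005 M), 20 °C, to about half conversion; recovered 12 recycled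
Reagents that add atoms: none
Why: Direct n→π* excitation of the β,γ-unsaturated ketone leads from the singlet state to α-cleavage (Norrish type 1) of the allylic C6–C9 bond, and the caged acyl/2-methylallyl radical pair recombines at the far allyl carbon C7. The closest known reaction type is the photochemical 1,3-acyl shift used for two-carbon ring expansion of 2-alkenylcycloalkanones. The seven-membered ring is not closed by attack on a π bond but by in-cage radical recombination that inserts C8 and C7 between C9 and C6, so ring B grows from five to seven members while ring A stays intact. No stereocentre is created: C9 becomes trigonal, so both C9 epimers converge, and C1, C2, C4 and C5 are untouched, which leaves the product cis-fused. The step needs cleavage on the allylic side and not at C5–C6, which the stabilised allyl radical secures, and singlet instead of triplet reactivity, which irradiation without a sensitiser secures so that the oxa-di-π-methane rearrangement stays out. Because the product is itself a β,γ-unsaturated ketone the reaction is stopped at a stationary mixture and the precursor is recycled.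

Step 9
Reactants: 13 cis-fused hydroazulen-6-one
Product: 15 trans-fused hydroazulen-6-one (5α-H; 4α-OMOM; 2α-OTBS; C8=C9), via potassium dienolate 14 (not isolated)
Conditions: KOt-Bu (3 equiv), t-BuOH/THF, 25 °C; then inverse quench into 10% aq AcOH at 0 °C; recovered 13 resubmitted
Reagents that add atoms: none
Why: Thermodynamic epimerisation of C5 by reversible α′-enolisation while the ketone rests as the extended dienolate (O–C6=C7–C8=C9), followed by kinetic α-protonation at C7 (deconjugative protonation of a potassium dienolate) that keeps the alkene at C8=C9; the trans fusion should prevail because it takes C6 away from the cis C4 alkoxy group and because angular-methyl hydroazulenones with the ketone in the seven-membered ring equilibrate toward trans, and the acetal oxygen is a poor nucleofuge so epimerisation should outrun E1cB loss.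

Step 10
Reactants: 15 trans-fused hydroazulen-6-one
Product: 16 trans-fused 6α-alcohol (6S; 4α-OMOM; 2α-OTBS)
Conditions: Li, NH3(l)/THF, EtOH, −78 °C; then NH4Cl
Reagents that add atoms: none
Why: Dissolving-metal reduction gives the more stable equatorial alcohol, here the 6α carbinol trans to the angular methyl, whereas hydride reagents would enter from the open α face and give the 6β epimer; the isolated alkene, the acetal and the silyl ether are inert.

Step 11
Reactants: 17 4-hydroxybenzoic acid
Product: 19 4-(tert-butyldimethylsilyloxy)benzoic acid, via silyl ester 18 (not isolated)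
Conditions: TBSCl (2.2 equiv), imidazole, DMF, 25 °C; then AcOH/THF/H2O, 25 °C
Reagents that add atoms: tert-butyldimethylsilyl chloride, CC(C)(C)[Si](C)(C)Cl
Why: Silylation of both acidic hydroxyls followed by selective hydrolysis of the much more labile silyl ester gives the phenol-protected acid (standard protection).

Step 12
Reactants: 16 trans-fused 6α-alcohol; 19 4-(tert-butyldimethylsilyloxy)benzoic acid
Product: 20 6α-[4-(tert-butyldimethylsilyloxy)benzoate] (4α-OMOM; 2α-OTBS)
Conditions: DCC, DMAP (cat.), CH2Cl2, 25 °C
Reagents that add atoms: none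
Why: Steglich esterification acylates the only free hydroxyl, the equatorial C6 carbinol, with retention at C6.

Step 13
Reactants: 20 6α-[4-(tert-butyldimethylsilyloxy)benzoate]
Product: 21 4α-alcohol (6α-aroate; 2α-OTBS)
Conditions: ZnBr2, n-PrSH, CH2Cl2, 0 °C
Reagents that add atoms: none
Why: Lewis-acid/thiol transacetalisation cleaves the methoxymethyl ether within minutes at 0 °C and should leave the alkyl and aryl silyl ethers, the ester and the alkene intact.

Step 14
Reactants: 21 4α-alcohol
Product: 22 trans-fused 4-ketone (6α-aroate; 2α-OTBS)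
Conditions: Dess–Martin periodinane, CH2Cl2, 0 → 25 °C
Reagents that add atoms: none
Why: Dess–Martin oxidation of the secondary C4 alcohol is non-basic, so the cyclopentanone forms without enolisation and the trans ring fusion at C5 as well as the β-acyloxy and β-silyloxy groups are preserved.

Step 15
Reactants: 22 trans-fused 4-ketone
Product: 23 bis-silyl ether of the target (4β-OH; 4α-isopropyl)
Conditions: iPrMgCl, CeCl3 (dried), THF, −78 °C; aq NH4Cl at −78 °C
Reagents that add atoms: isopropylmagnesium chloride, CC(C)[Mg]Cl
Why: Organocerium 1,2-addition: the weakly basic isopropylcerium reagent adds to the cyclopentanone faster than to the hindered, electron-rich aryl ester and without enolisation, β-elimination or hydride transfer, and attack anti to the C5–C6 bond (α face, opposite the angular methyl) gives the 4R carbinol with the hydroxyl β and the isopropyl group α.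

Step 16
Reactants: 23 bis-silyl ether of the target
Product: 24 target
Conditions: HF·pyridine, pyridine/THF, 0 → 25 °C
Reagents that add atoms: none
Why: Fluoride-mediated desilylation removes the aryl and the hindered secondary alkyl silyl ethers in a buffered, non-basic medium in which the benzoate, the tertiary alcohol and the trisubstituted alkene should survive without acyl migration.

Compound list
1 | methyl 3-methylbut-2-enoate | CC(C)=CC(=O)OC | starting material
2 | lithium dienolate of 1 (lithium 1-methoxy-3-methylbuta-1,3-dien-1-olate) | [Li+].COC([O-])=CC(C)=C | intermediate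
3 | methyl 2-(hydroxymethyl)-3-methylbut-3-enoate (racemic) | COC(=O)C(CO)C(C)=C | intermediate
4 | methyl 2-(iodomethyl)-3-methylbut-3-enoate (racemic) | COC(=O)C(CI)C(C)=C | intermediate
5 | (S)-4-(tert-butyldimethylsilyloxy)cyclopent-2-enone | O=C1C[C@H](O[Si](C)(C)C(C)(C)C)C=C1 | starting material
6 | [2-(methoxycarbonyl)-3-methylbut-3-en-1-yl]zinc iodide | COC(=O)C(C[Zn]I)C(C)=C | intermediate
7 | methyl 3-methyl-2-{[trans-5-(tert-butyldimethylsilyloxy)-3-(trimethylsilyloxy)cyclopent-2-en-1-yl]methyl}but-3-enoate (side-chain epimers) | C[Si](C)(C)OC1=C[C@H](CC(C(=O)OC)C(C)=C)[C@@H](O[Si](C)(C)C(C)(C)C)C1 | intermediate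
8 | methyl 2-{[(5S)-5-(tert-butyldimethylsilyloxy)-3-oxocyclopent-1-en-1-yl]methyl}-3-methylbut-3-enoate (side-chain epimers) | O=C1C=C(CC(C(=O)OC)C(C)=C)[C@@H](O[Si](C)(C)C(C)(C)C)C1 | intermediate
9 | lithium enolate formed by methyl addition to 8 (methyl trans to the silyloxy group) | [Li+].[O-]C1=C[C@@](C)(CC(C(=O)OC)C(C)=C)[C@@H](O[Si](C)(C)C(C)(C)C)C1 | intermediate
10 | cis-diquinane-4,6-dione: 1β-methyl, 2α-OTBS, 5β-H, C9 isopropenyl (C9 epimers) | CC(=C)C1C[C@]2(C)[C@H](C1=O)C(=O)C[C@@H]2O[Si](C)(C)C(C)(C)C | intermediate
11 | 4α-hydroxy-cis-diquinan-6-one: 1β-methyl, 2α-OTBS, 5β-H, C9 isopropenyl | CC(=C)C1C[C@]2(C)[C@H](C1=O)[C@H](O)C[C@@H]2O[Si](C)(C)C(C)(C)C | intermediate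
12 | 4α-(methoxymethoxy)-cis-diquinan-6-one: 1β-methyl, 2α-OTBS, 5β-H, C9 isopropenyl (precursor of the key step) | CC(=C)C1C[C@]2(C)[C@H](C1=O)[C@H](OCOC)C[C@@H]2O[Si](C)(C)C(C)(C)C | intermediate
13 | cis-fused hydroazulen-6-one: 1β-methyl, 5β-H, 4α-OMOM, 2α-OTBS, C8=C9 (product of the key step) | CC1=CC[C@]2(C)[C@H](C(=O)C1)[C@H](OCOC)C[C@@H]2O[Si](C)(C)C(C)(C)C | intermediate
14 | potassium dienolate of 13 and 15 (O–C6=C7–C8=C9; C5 equilibrating) | [K+].CC1=CC[C@]2(C)C(C([O-])=C1)[C@H](OCOC)C[C@@H]2O[Si](C)(C)C(C)(C)C | intermediate
15 | trans-fused hydroazulen-6-one: 1β-methyl, 5α-H, 4α-OMOM, 2α-OTBS, C8=C9 | CC1=CC[C@]2(C)[C@@H](C(=O)C1)[C@H](OCOC)C[C@@H]2O[Si](C)(C)C(C)(C)C | intermediate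
16 | trans-fused 6α-alcohol (6S): 4α-OMOM, 2α-OTBS, C8=C9 | CC1=CC[C@]2(C)[C@@H]([C@@H](O)C1)[C@H](OCOC)C[C@@H]2O[Si](C)(C)C(C)(C)C | intermediate
17 | 4-hydroxybenzoic acid | O=C(O)c1ccc(O)cc1 | starting material
18 | tert-butyldimethylsilyl 4-(tert-butyldimethylsilyloxy)benzoate | CC(C)(C)[Si](C)(C)OC(=O)c1ccc(O[Si](C)(C)C(C)(C)C)cc1 | intermediate
19 | 4-(tert-butyldimethylsilyloxy)benzoic acid | O=C(O)c1ccc(O[Si](C)(C)C(C)(C)C)cc1 | intermediate
20 | 6α-[4-(tert-butyldimethylsilyloxy)benzoyloxy] trans-hydroazulene: 4α-OMOM, 2α-OTBS | CC1=CC[C@]2(C)[C@@H]([C@@H](OC(=O)c3ccc(O[Si](C)(C)C(C)(C)C)cc3)C1)[C@H](OCOC)C[C@@H]2O[Si](C)(C)C(C)(C)C | intermediate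
21 | 4α-alcohol: 6α-aroate, 2α-OTBS | CC1=CC[C@]2(C)[C@@H]([C@@H](OC(=O)c3ccc(O[Si](C)(C)C(C)(C)C)cc3)C1)[C@H](O)C[C@@H]2O[Si](C)(C)C(C)(C)C | intermediate
22 | trans-fused 4-ketone: 6α-aroate, 2α-OTBS, 5α-H | CC1=CC[C@]2(C)[C@@H]([C@@H](OC(=O)c3ccc(O[Si](C)(C)C(C)(C)C)cc3)C1)C(=O)C[C@@H]2O[Si](C)(C)C(C)(C)C | intermediate
23 | 2-O,4′-O-bis(tert-butyldimethylsilyl) derivative of the target (4β-OH, 4α-isopropyl) | CC1=CC[C@]2(C)[C@@H]([C@@H](OC(=O)c3ccc(O[Si](C)(C)C(C)(C)C)cc3)C1)[C@](O)(C(C)C)C[C@@H]2O[Si](C)(C)C(C)(C)C | intermediate
24 | target, (1R,2S,4R,5S,6S) in daucane numbering | CC1=CC[C@]2(C)[C@@H]([C@@H](OC(=O)c3ccc(O)cc3)C1)[C@](O)(C(C)C)C[C@@H]2O | target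

Total step count: 16. Longest linear sequence: 15 steps (steps 1–10 and 12–16, from methyl 3-methylbut-2-enoate; 13 steps from enone 5).

Steps most likely to fail

Step 8 (photochemical ring expansion). The excited ketone may lose carbon monoxide, fall back to the diquinane, or drift into triplet chemistry, so that the stationary mixture stays poor in 13. The fallback closes the seven-membered ring by olefin metathesis instead and sets out from enone 5. Conjugate addition of allyltributylstannane promoted by TBSOTf would give the tert-butyldimethylsilyl enol ether F1, and Saegusa oxidation with Pd(OAc)2 the 3-allyl enone F2. Me2CuLi would add anti to the silyl ether to give the lithium enolate F3, which after transmetalation with ZnCl2 is trapped with 3-methylbut-3-enal as the aldol F4 (side chain trans to the allyl group; diastereomers separated). Ring-closing metathesis with the second-generation Grubbs catalyst would form the C8=C9 bond and give the trans-fused keto alcohol F5, and esterification with acid 19 (DCC, DMAP) leads to ketone 22, where the route is rejoined before step 15.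

Step 9 (correction of C5). The potassium dienolate may exchange the C5 proton too slowly, may not favour the trans fusion, or its α′-enolate may expel the C4 alkoxy group. The fallback sets out from 13 and lets the alkene move into conjugation on purpose: DBU in toluene at 25 °C equilibrates C5 at the stage of the neutral conjugated enone, from which the trans-fused conjugated enone F6 is separated and the cis isomer resubmitted. Silylation under equilibrating conditions (Me3SiCl, NaI, Et3N, MeCN) would convert F6 into the through-conjugated trimethylsilyl dienol ether F7, and cold dilute acetic acid would protonate F7 at C7 and return the β,γ-unsaturated ketone 15.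

Step 6 (mono-reduction of the 1,3-dione). Hydride may not discriminate between the two carbonyl groups or may reduce both. The fallback sets out from 10 and reduces both carbonyls on purpose (NaBH4 in excess, MeOH, 0 °C) to the diol F8. The less hindered C4 hydroxyl would then be protected selectively (MOMCl, iPr2NEt, 0 °C; the C6 hydroxyl lies between two methine carbons) as the mono-methoxymethyl ether F9, and Dess–Martin oxidation of the remaining C6 carbinol returns the route to 12.

Further compounds
F1 | step 8 | tert-butyldimethylsilyl enol ether of trans-3-allyl-4-(tert-butyldimethylsilyloxy)cyclopentanone | CC(C)(C)[Si](C)(C)OC1=C[C@H](CC=C)[C@@H](O[Si](C)(C)C(C)(C)C)C1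
F2 | step 8 | (4S)-3-allyl-4-(tert-butyldimethylsilyloxy)cyclopent-2-enone | O=C1C=C(CC=C)[C@@H](O[Si](C)(C)C(C)(C)C)C1
F3 | step 8 | lithium enolate from methyl addition to F2 (methyl trans to the silyloxy group) | [Li+].[O-]C1=C[C@@](C)(CC=C)[C@@H](O[Si](C)(C)C(C)(C)C)C1
F4 | step 8 | aldol of F3 with 3-methylbut-3-enal: 3-allyl-2-(1-hydroxy-3-methylbut-3-enyl)-3-methyl-4-(tert-butyldimethylsilyloxy)cyclopentanone (side chain trans to allyl) | C=CC[C@]1(C)[C@@H]([C@@H](O)CC(C)=C)C(=O)C[C@@H]1O[Si](C)(C)C(C)(C)C
F5 | step 8 | trans-fused 6α-hydroxy-hydroazulen-4-one: 2α-OTBS, C8=C9 | CC1=CC[C@]2(C)[C@@H]([C@@H](O)C1)C(=O)C[C@@H]2O[Si](C)(C)C(C)(C)C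
F6 | step 9 | trans-fused conjugated enone (C6 ketone, C7=C8): 4α-OMOM, 2α-OTBS | CC1=CC(=O)[C@H]2[C@H](OCOC)C[C@H](O[Si](C)(C)C(C)(C)C)[C@]2(C)CC1
F7 | step 9 | through-conjugated trimethylsilyl dienol ether of 15 (C6–OSiMe3, C6=C7, C8=C9) | CC1=CC[C@]2(C)[C@@H](C(O[Si](C)(C)C)=C1)[C@H](OCOC)C[C@@H]2O[Si](C)(C)C(C)(C)C
F8 | step 6 | cis-diquinane-4,6-diol: 4α-OH, 2α-OTBS, C9 isopropenyl (C6 and C9 epimers) | CC(=C)C1C[C@]2(C)[C@H](C1O)[C@H](O)C[C@@H]2O[Si](C)(C)C(C)(C)C
F9 | step 6 | 4α-(methoxymethoxy)-cis-diquinan-6-ol: 2α-OTBS, C9 isopropenyl (C6 and C9 epimers) | CC(=C)C1C[C@]2(C)[C@H](C1O)[C@H](OCOC)C[C@@H]2O[Si](C)(C)C(C)(C)C
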